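**Retrosynthetic overview**
- Target ⇐ desilylation and C6 acetylation; the butenolide is attached by B-alkyl Suzuki coupling at a C9 vinyl group; 6α-OH and 5α-H come from hydroboration of a Δ5 alkene.
- Ring B ⇐ Diels–Alder reaction of a 1-vinyl-2-methylcyclohexene (ring A) with but-2-ynal, which brings C8, C9, C11, C17 and the C8=C9 alkene.
- Ring A diene ⇐ bicyclic α-alkylidene γ-lactone (lactone → vinyl; 2α-OH by hydroboration, oxidation, hydride reduction).
- Key step: ring A and the lactone ring form together in an enantioselective rhodium-catalysed intramolecular [4+2] cycloaddition of a dienyl but-2-ynoate, setting the C4 quaternary centre.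
- Ring order: ring A + temporary lactone (one operation) → ring B → butenolide ring attached last.

Assumptions and conventions: positions are quoted in labdane numbering (C1–C20); TBS = tert-butyl(dimethyl)silyl; the (S)-BINAP rhodium catalyst is assumed to give the (3aS)-lactone 7, otherwise the mirror-image ligand is used.

**Step 1**
Reactants: 1 prop-2-enal (acrolein); 2 ethyl 2-(triphenylphosphoranylidene)propanoate
Product: 3 ethyl (2E)-2-methylpenta-2,4-dienoate
Conditions: CH2Cl2, 0 °C → rt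
Reagents that add atoms: none
Why: Wittig olefination with a stabilised α-methyl ylide gives the (E)-trisubstituted dienoate.

**Step 2**
Reactants: 3 ethyl (2E)-2-methylpenta-2,4-dienoate
Product: 4 (2E)-2-methylpenta-2,4-dien-1-ol
Conditions: i-Bu2AlH (2.2 equiv), CH2Cl2, −78 → 0 °C; aq. potassium sodium tartrate
Reagents that add atoms: none
Why: 1,2-reduction of the conjugated ester by the aluminium hydride gives the dienol and leaves the diene untouched.

**Step 3**
Reactants: 4 (2E)-2-methylpenta-2,4-dien-1-ol; 5 but-2-ynoic acid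
Product: 6 (2E)-2-methylpenta-2,4-dien-1-yl but-2-ynoate
Conditions: DCC, DMAP (5 mol %), CH2Cl2, −20 → 0 °C
Reagents that add atoms: none
Why: Steglich esterification links diene and ynoate through the three-atom ester tether; low temperature and little DMAP suppress ynoate-to-allenoate isomerization.

**Step 4 (key step)**
Reactants: 6 (2E)-2-methylpenta-2,4-dien-1-yl but-2-ynoate
Product: 7 (3aS)-3a,7-dimethyl-3a,6-dihydro-2-benzofuran-1(3H)-one
Conditions: [Rh(cod)Cl]2 (5 mol %), (S)-BINAP (11 mol %), AgSbF6 (20 mol %), ClCH2CH2Cl, 25 → 60 °C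
Reagents that add atoms: none
Why: Proposed new method: a cationic monovalent rhodium–BINAP complex coordinates the ynoate and the proximal diene C=C, enantio-determining oxidative cyclization forms the C4–C5 bond with the quaternary centre, and allyl-rhodium reductive elimination closes the cyclohexa-1,4-diene so that lactone and carbocycle form together with no thermal background reaction at this temperature; the closest known reactions are the rhodium-catalysed enantioselective intramolecular [4+2] cycloaddition of ether-tethered dienynes and the rhodium–BINAP cycloisomerization of ester-tethered 1,6-enynes.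

**Step 5**
Reactants: 7 (3aS)-3a,7-dimethyl-3a,6-dihydro-2-benzofuran-1(3H)-one
Product: 8 (3aS)-5-hydroxy-3a,7-dimethyl-3a,4,5,6-tetrahydro-2-benzofuran-1(3H)-one (both C5 epimers)
Conditions: 9-BBN-H (1.3 equiv), THF, 0 °C → rt; then 30% H2O2, aq. NaOAc, 0 °C
Reagents that add atoms: hydrogen peroxide, OO
Why: Hydroboration–oxidation in which 9-BBN attacks only the isolated cis-disubstituted alkene (the tetrasubstituted enoate is inert) and places boron on the carbon remote from the quaternary centre; the carbinol configuration is erased in step 6.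

**Step 6**
Reactants: 8 (3aS)-5-hydroxy-3a,7-dimethyl-3a,4,5,6-tetrahydro-2-benzofuran-1(3H)-one
Product: 9 (3aS)-3a,7-dimethyl-3a,4-dihydro-2-benzofuran-1,5(3H,6H)-dione
Conditions: Dess–Martin periodinane, NaHCO3, CH2Cl2, 0 °C → rt
Reagents that add atoms: none
Why: Buffered Dess–Martin oxidation converts both epimers to one ketone without moving the enoate double bond.

**Step 7**
Reactants: 9 (3aS)-3a,7-dimethyl-3a,4-dihydro-2-benzofuran-1,5(3H,6H)-dione
Product: 10 (3aS,5R)-5-hydroxy-3a,7-dimethyl-3a,4,5,6-tetrahydro-2-benzofuran-1(3H)-one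
Conditions: Li(s-Bu)3BH, THF, −78 °C; then H2O
Reagents that add atoms: none
Why: Bulky trialkylborohydride reduction in which hydride enters anti to the angular 3a-methyl group, which stands perpendicular to the rigid bicyclic lactone, so the new hydroxyl is cis to that methyl (the future 2α-OH); the lactone and the tetrasubstituted enoate are not reduced at −78 °C.

**Step 8**
Reactants: 10 (3aS,5R)-5-hydroxy-3a,7-dimethyl-3a,4,5,6-tetrahydro-2-benzofuran-1(3H)-one
Product: 12 (1R,5S)-4-ethenyl-5-(hydroxymethyl)-3,5-dimethylcyclohex-3-en-1-ol, via lactol 11 (not isolated)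
Conditions: i-Bu2AlH (2.3 equiv), CH2Cl2, −78 °C; then Ph3P=CH2 (from Ph3PCH3Br, KN(SiMe3)2; 5 equiv), THF, −78 °C → rt
Reagents that add atoms: methylenetriphenylphosphorane, C=P(c1ccccc1)(c1ccccc1)c1ccccc1
Why: Lactone-to-lactol reduction followed by in situ Wittig methylenation of the ring-opened hydroxy enal gives the 1-vinylcyclohexene diene and frees the C19 hydroxyl in one flask.

**Step 9**
Reactants: 12 (1R,5S)-4-ethenyl-5-(hydroxymethyl)-3,5-dimethylcyclohex-3-en-1-ol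
Product: 13 tert-butyl({(1S,5R)-5-[(tert-butyldimethylsilyl)oxy]-2-ethenyl-1,3-dimethylcyclohex-2-en-1-yl}methoxy)dimethylsilane
Conditions: TBSCl (3 equiv), imidazole, DMF, rt → 40 °C
Reagents that add atoms: tert-butyl(chloro)dimethylsilane, CC(C)(C)[Si](C)(C)Cl
Why: Silylation protects both hydroxyls, and the equatorial C2-OTBS group (cis to the C4 methyl) fixes the ring A half-chair with the C4 CH2OTBS group axial.

**Step 10**
Reactants: 14 but-2-yn-1-ol
Product: 15 but-2-ynal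
Conditions: activated MnO2 (excess), CH2Cl2, rt; filtered and used as a solution
Reagents that add atoms: none
Why: Manganese dioxide oxidation of a propargylic alcohol stops cleanly at the ynal.

**Step 11**
Reactants: 13 bis-TBS diene; 15 but-2-ynal
Product: 16 (5S,7R,8aS)-7-{[tert-butyl(dimethyl)silyl]oxy}-5-({[tert-butyl(dimethyl)silyl]oxy}methyl)-2,5,8a-trimethyl-3,5,6,7,8,8a-hexahydronaphthalene-1-carbaldehyde
Conditions: Me2AlCl (1.1 equiv), CH2Cl2, −78 → −20 °C
Reagents that add atoms: none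
Why: Lewis acid-promoted Diels–Alder reaction of an alkyne dienophile with a 1-vinylcyclohexene, in which the CH2 terminus of the diene bonds to the β-carbon of the ynal and C10 to the α-carbon (through the tertiary allyl-cation-like transition state), and the dienophile adds to the face of C10 opposite the axial CH2OTBS group, so the angular methyl ends cis to CH2OTBS and the C8=C9 alkene is formed directly.

**Step 12**
Reactants: 16 enal
Product: 17 (5S,7R,8aR)-7-{[tert-butyl(dimethyl)silyl]oxy}-5-({[tert-butyl(dimethyl)silyl]oxy}methyl)-1-ethenyl-2,5,8a-trimethyl-3,5,6,7,8,8a-hexahydronaphthalene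
Conditions: Ph3P=CH2 (from Ph3PCH3Br, KN(SiMe3)2), THF, −78 → 0 °C
Reagents that add atoms: methylenetriphenylphosphorane, C=P(c1ccccc1)(c1ccccc1)c1ccccc1
Why: Wittig methylenation of the hindered enal gives the C11=C12 vinyl group needed for the side-chain coupling.

**Step 13**
Reactants: 17 vinyl triene; 18 4-bromofuran-2(5H)-one
Product: 22 4-{2-[(4S,4aR,5S,7R,8aS)-7-{[tert-butyl(dimethyl)silyl]oxy}-5-({[tert-butyl(dimethyl)silyl]oxy}methyl)-4-hydroxy-2,5,8a-trimethyl-3,4,4a,5,6,7,8,8a-octahydronaphthalen-1-yl]ethyl}furan-2(5H)-one, via alkyl-9-BBN adduct 19 (not isolated), via bis-borane 20 (not isolated), via boronic acid 21 (not isolated)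
Conditions: 9-BBN-H (1.2 equiv), THF, 0 °C → rt; BH3·THF (2 equiv), 0 °C → rt; H2O; 18, Pd(dppf)Cl2 (10 mol %), AsPh3, K3PO4, DMF/H2O, rt; Me3NO·2H2O, 60 °C
Reagents that add atoms: trimethylamine N-oxide, C[N+](C)(C)[O-]
Why: Sequential chemoselective hydroborations (9-BBN at the terminal vinyl carbon, then BH3 at C6 of the trisubstituted Δ5 alkene from the α-face, anti to the β-axial C10 methyl and C4 CH2OTBS groups, giving 5α-H and a 6α-boryl group, while the hindered tetrasubstituted C8=C9 alkene does not react) are followed by a B-alkyl Suzuki–Miyaura coupling in which only the primary alkyl-9-BBN transfers, and amine-oxide oxidation of the remaining C–B bond with retention gives the 6α-alcohol without exposing the butenolide to borane or peroxide.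

**Step 14**
Reactants: 22 butenolide 6α-alcohol
Product: 23 (1S,4aS,6R,8S,8aR)-6-{[tert-butyl(dimethyl)silyl]oxy}-8-({[tert-butyl(dimethyl)silyl]oxy}methyl)-3,4a,8-trimethyl-4-[2-(5-oxo-2,5-dihydrofuran-3-yl)ethyl]-1,2,4a,5,6,7,8,8a-octahydronaphthalen-1-yl acetate
Conditions: Ac2O, DMAP, pyridine, CH2Cl2, rt
Reagents that add atoms: acetic anhydride, CC(=O)OC(C)=O
Why: DMAP-catalysed acetylation of the only free hydroxyl places the acetate on C6 with no need to differentiate it from the C2 and C19 oxygens.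

**Step 15**
Reactants: 23 bis-TBS acetate
Product: 24 (1S,4aS,6R,8S,8aR)-6-hydroxy-8-(hydroxymethyl)-3,4a,8-trimethyl-4-[2-(5-oxo-2,5-dihydrofuran-3-yl)ethyl]-1,2,4a,5,6,7,8,8a-octahydronaphthalen-1-yl acetate (CNP0231903.1)
Conditions: HF·pyridine, pyridine/THF, 0 °C → rt
Reagents that add atoms: none
Why: Fluoride-mediated desilylation removes both TBS ethers under mildly acidic conditions that spare the acetate, the butenolide and the tetrasubstituted alkene, and the 6α-acetate cannot migrate to the distant 2α- or 19-hydroxyl.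

**Compound list**
1 | prop-2-enal (acrolein) | C=CC=O | starting material
2 | ethyl 2-(triphenylphosphoranylidene)propanoate | CCOC(=O)C(C)=P(c1ccccc1)(c1ccccc1)c1ccccc1 | starting material
3 | ethyl (2E)-2-methylpenta-2,4-dienoate | CCOC(=O)/C(C)=C/C=C | intermediate
4 | (2E)-2-methylpenta-2,4-dien-1-ol | OC/C(C)=C/C=C | intermediate
5 | but-2-ynoic acid | CC#CC(=O)O | starting material
6 | (2E)-2-methylpenta-2,4-dien-1-yl but-2-ynoate | CC#CC(=O)OC/C(C)=C/C=C | intermediate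
7 | (3aS)-3a,7-dimethyl-3a,6-dihydro-2-benzofuran-1(3H)-one | CC1=C2C(=O)OC[C@@]2(C)C=CC1 | intermediate
8 | (3aS)-5-hydroxy-3a,7-dimethyl-3a,4,5,6-tetrahydro-2-benzofuran-1(3H)-one, both C5 epimers | CC1=C2C(=O)OC[C@@]2(C)CC(O)C1 | intermediate
9 | (3aS)-3a,7-dimethyl-3a,4-dihydro-2-benzofuran-1,5(3H,6H)-dione | CC1=C2C(=O)OC[C@@]2(C)CC(=O)C1 | intermediate
10 | (3aS,5R)-5-hydroxy-3a,7-dimethyl-3a,4,5,6-tetrahydro-2-benzofuran-1(3H)-one (OH cis to the 3a-methyl) | CC1=C2C(=O)OC[C@@]2(C)C[C@H](O)C1 | intermediate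
11 | (3aS,5R)-3a,7-dimethyl-1,3,3a,4,5,6-hexahydro-2-benzofuran-1,5-diol (lactol, both C1 epimers) | CC1=C2C(O)OC[C@@]2(C)C[C@H](O)C1 | intermediate
12 | (1R,5S)-4-ethenyl-5-(hydroxymethyl)-3,5-dimethylcyclohex-3-en-1-ol | C=CC1=C(C)C[C@@H](O)C[C@]1(C)CO | intermediate
13 | tert-butyl({(1S,5R)-5-[(tert-butyldimethylsilyl)oxy]-2-ethenyl-1,3-dimethylcyclohex-2-en-1-yl}methoxy)dimethylsilane | C=CC1=C(C)C[C@@H](O[Si](C)(C)C(C)(C)C)C[C@]1(C)CO[Si](C)(C)C(C)(C)C | intermediate
14 | but-2-yn-1-ol | CC#CCO | starting material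
15 | but-2-ynal | CC#CC=O | intermediate
16 | (5S,7R,8aS)-7-{[tert-butyl(dimethyl)silyl]oxy}-5-({[tert-butyl(dimethyl)silyl]oxy}methyl)-2,5,8a-trimethyl-3,5,6,7,8,8a-hexahydronaphthalene-1-carbaldehyde | O=CC1=C(C)CC=C2[C@]1(C)C[C@@H](O[Si](C)(C)C(C)(C)C)C[C@]2(C)CO[Si](C)(C)C(C)(C)C | intermediate
17 | (5S,7R,8aR)-7-{[tert-butyl(dimethyl)silyl]oxy}-5-({[tert-butyl(dimethyl)silyl]oxy}methyl)-1-ethenyl-2,5,8a-trimethyl-3,5,6,7,8,8a-hexahydronaphthalene | C=CC1=C(C)CC=C2[C@]1(C)C[C@@H](O[Si](C)(C)C(C)(C)C)C[C@]2(C)CO[Si](C)(C)C(C)(C)C | intermediate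
18 | 4-bromofuran-2(5H)-one | O=C1C=C(Br)CO1 | starting material
19 | 9-{2-[(5S,7R,8aR)-7-{[tert-butyl(dimethyl)silyl]oxy}-5-({[tert-butyl(dimethyl)silyl]oxy}methyl)-2,5,8a-trimethyl-3,5,6,7,8,8a-hexahydronaphthalen-1-yl]ethyl}-9-borabicyclo[3.3.1]nonane | CC1=C(CCB2C3CCCC2CCC3)[C@@]2(C)C[C@@H](O[Si](C)(C)C(C)(C)C)C[C@](C)(CO[Si](C)(C)C(C)(C)C)C2=CC1 | intermediate
20 | [(1S,4aS,6R,8S,8aR)-4-[2-(9-borabicyclo[3.3.1]nonan-9-yl)ethyl]-6-{[tert-butyl(dimethyl)silyl]oxy}-8-({[tert-butyl(dimethyl)silyl]oxy}methyl)-3,4a,8-trimethyl-1,2,4a,5,6,7,8,8a-octahydronaphthalen-1-yl]borane | B[C@H]1CC(C)=C(CCB2C3CCCC2CCC3)[C@@]2(C)C[C@@H](O[Si](C)(C)C(C)(C)C)C[C@](C)(CO[Si](C)(C)C(C)(C)C)[C@H]12 | intermediate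
21 | [(1S,4aS,6R,8S,8aR)-6-{[tert-butyl(dimethyl)silyl]oxy}-8-({[tert-butyl(dimethyl)silyl]oxy}methyl)-3,4a,8-trimethyl-4-[2-(5-oxo-2,5-dihydrofuran-3-yl)ethyl]-1,2,4a,5,6,7,8,8a-octahydronaphthalen-1-yl]boronic acid | OB(O)[C@H]1CC(C)=C(CCC2=CC(=O)OC2)[C@@]2(C)C[C@@H](O[Si](C)(C)C(C)(C)C)C[C@](C)(CO[Si](C)(C)C(C)(C)C)[C@H]12 | intermediate
22 | 4-{2-[(4S,4aR,5S,7R,8aS)-7-{[tert-butyl(dimethyl)silyl]oxy}-5-({[tert-butyl(dimethyl)silyl]oxy}methyl)-4-hydroxy-2,5,8a-trimethyl-3,4,4a,5,6,7,8,8a-octahydronaphthalen-1-yl]ethyl}furan-2(5H)-one | O[C@H]1CC(C)=C(CCC2=CC(=O)OC2)[C@@]2(C)C[C@@H](O[Si](C)(C)C(C)(C)C)C[C@](C)(CO[Si](C)(C)C(C)(C)C)[C@H]12 | intermediate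
23 | (1S,4aS,6R,8S,8aR)-6-{[tert-butyl(dimethyl)silyl]oxy}-8-({[tert-butyl(dimethyl)silyl]oxy}methyl)-3,4a,8-trimethyl-4-[2-(5-oxo-2,5-dihydrofuran-3-yl)ethyl]-1,2,4a,5,6,7,8,8a-octahydronaphthalen-1-yl acetate | CC(=O)O[C@H]1CC(C)=C(CCC2=CC(=O)OC2)[C@@]2(C)C[C@@H](O[Si](C)(C)C(C)(C)C)C[C@](C)(CO[Si](C)(C)C(C)(C)C)[C@H]12 | intermediate
24 | (1S,4aS,6R,8S,8aR)-6-hydroxy-8-(hydroxymethyl)-3,4a,8-trimethyl-4-[2-(5-oxo-2,5-dihydrofuran-3-yl)ethyl]-1,2,4a,5,6,7,8,8a-octahydronaphthalen-1-yl acetate | CC(=O)O[C@H]1CC(C)=C(CCC2=CC(=O)OC2)[C@@]2(C)C[C@@H](O)C[C@](C)(CO)[C@H]12 | target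

**Step count and risk**
Total: 15 steps. Longest linear sequence: 14 steps (steps 1–9 and 11–15); step 10 is a one-step side branch.

Most likely to fail:

- **Step 4 (enantioselective [4+2] with an ester tether and a quaternary centre).** Fallback, setting out from 5: esterify 5 with commercial 2-methylprop-2-en-1-ol (DCC, DMAP) to 2-methylprop-2-en-1-yl but-2-ynoate F1. Then run a [Rh(cod)2]BF4/(S)-tol-BINAP-catalysed [2+2+2] cycloaddition of this 1,6-enyne with acetylene (1 atm); the quaternary centre is set in the oxidative cyclization of the 1,1-disubstituted alkene, and the product is (3aS)-3a,7-dimethyl-3a,4-dihydro-2-benzofuran-1(3H)-one F2. 9-BBN adds to the terminal C5=C6 bond of this dienoate with boron on C5, and H2O2/NaOAc gives 8, where the route is rejoined (the C5 configuration is erased in step 6).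

- **Step 11 (Diels–Alder reaction of a hindered diene with an ynal; possible hetero-Diels–Alder or ene reaction at the aldehyde, and face selectivity).** Fallback, setting out from 13: use commercial methyl but-2-ynoate as dienophile with EtAlCl2 in CH2Cl2 (or neat at 110 °C), which removes the reactive aldehyde carbonyl and gives methyl (5S,7R,8aS)-7-{[tert-butyl(dimethyl)silyl]oxy}-5-({[tert-butyl(dimethyl)silyl]oxy}methyl)-2,5,8a-trimethyl-3,5,6,7,8,8a-hexahydronaphthalene-1-carboxylate F3. i-Bu2AlH reduction gives the allylic alcohol [(5S,7R,8aS)-7-{[tert-butyl(dimethyl)silyl]oxy}-5-({[tert-butyl(dimethyl)silyl]oxy}methyl)-2,5,8a-trimethyl-3,5,6,7,8,8a-hexahydronaphthalen-1-yl]methanol F4, and MnO2 oxidation returns 16.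

- **Step 13 (four events in one flask).** Fallback, setting out from 16, carries out the hydroboration before any boron–carbon coupling partner or lactone is present. BH3·THF reduces the aldehyde and hydroborates the Δ5 alkene from the α-face; NaOH/H2O2 then gives (1S,4aS,6R,8S,8aR)-6-{[tert-butyl(dimethyl)silyl]oxy}-8-({[tert-butyl(dimethyl)silyl]oxy}methyl)-4-(hydroxymethyl)-3,4a,8-trimethyl-1,2,4a,5,6,7,8,8a-octahydronaphthalen-1-ol F5. MnO2 oxidises only the allylic primary alcohol to (4S,4aR,5S,7R,8aS)-7-{[tert-butyl(dimethyl)silyl]oxy}-5-({[tert-butyl(dimethyl)silyl]oxy}methyl)-4-hydroxy-2,5,8a-trimethyl-3,4,4a,5,6,7,8,8a-octahydronaphthalene-1-carbaldehyde F6. Ac2O/DMAP gives (1S,4aS,6R,8S,8aR)-6-{[tert-butyl(dimethyl)silyl]oxy}-8-({[tert-butyl(dimethyl)silyl]oxy}methyl)-4-formyl-3,4a,8-trimethyl-1,2,4a,5,6,7,8,8a-octahydronaphthalen-1-yl acetate F7. Ph3P=CH2 at −78 °C gives (1S,4aS,6R,8S,8aR)-6-{[tert-butyl(dimethyl)silyl]oxy}-8-({[tert-butyl(dimethyl)silyl]oxy}methyl)-4-ethenyl-3,4a,8-trimethyl-1,2,4a,5,6,7,8,8a-octahydronaphthalen-1-yl acetate F8. 9-BBN hydroboration of the vinyl group and Suzuki coupling with 18 then give 23 directly, so steps 12–14 are replaced and the route is rejoined at 23.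

**Further compounds**
F1 | step 4 | 2-methylprop-2-en-1-yl but-2-ynoate | CC#CC(=O)OCC(C)=C
F2 | step 4 | (3aS)-3a,7-dimethyl-3a,4-dihydro-2-benzofuran-1(3H)-one | CC1=C2C(=O)OC[C@@]2(C)CC=C1
F3 | step 11 | methyl (5S,7R,8aS)-7-{[tert-butyl(dimethyl)silyl]oxy}-5-({[tert-butyl(dimethyl)silyl]oxy}methyl)-2,5,8a-trimethyl-3,5,6,7,8,8a-hexahydronaphthalene-1-carboxylate | COC(=O)C1=C(C)CC=C2[C@]1(C)C[C@@H](O[Si](C)(C)C(C)(C)C)C[C@]2(C)CO[Si](C)(C)C(C)(C)C
F4 | step 11 | [(5S,7R,8aS)-7-{[tert-butyl(dimethyl)silyl]oxy}-5-({[tert-butyl(dimethyl)silyl]oxy}methyl)-2,5,8a-trimethyl-3,5,6,7,8,8a-hexahydronaphthalen-1-yl]methanol | OCC1=C(C)CC=C2[C@]1(C)C[C@@H](O[Si](C)(C)C(C)(C)C)C[C@]2(C)CO[Si](C)(C)C(C)(C)C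
F5 | step 13 | (1S,4aS,6R,8S,8aR)-6-{[tert-butyl(dimethyl)silyl]oxy}-8-({[tert-butyl(dimethyl)silyl]oxy}methyl)-4-(hydroxymethyl)-3,4a,8-trimethyl-1,2,4a,5,6,7,8,8a-octahydronaphthalen-1-ol | O[C@H]1CC(C)=C(CO)[C@@]2(C)C[C@@H](O[Si](C)(C)C(C)(C)C)C[C@](C)(CO[Si](C)(C)C(C)(C)C)[C@H]12
F6 | step 13 | (4S,4aR,5S,7R,8aS)-7-{[tert-butyl(dimethyl)silyl]oxy}-5-({[tert-butyl(dimethyl)silyl]oxy}methyl)-4-hydroxy-2,5,8a-trimethyl-3,4,4a,5,6,7,8,8a-octahydronaphthalene-1-carbaldehyde | O[C@H]1CC(C)=C(C=O)[C@@]2(C)C[C@@H](O[Si](C)(C)C(C)(C)C)C[C@](C)(CO[Si](C)(C)C(C)(C)C)[C@H]12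
F7 | step 13 | (1S,4aS,6R,8S,8aR)-6-{[tert-butyl(dimethyl)silyl]oxy}-8-({[tert-butyl(dimethyl)silyl]oxy}methyl)-4-formyl-3,4a,8-trimethyl-1,2,4a,5,6,7,8,8a-octahydronaphthalen-1-yl acetate | CC(=O)O[C@H]1CC(C)=C(C=O)[C@@]2(C)C[C@@H](O[Si](C)(C)C(C)(C)C)C[C@](C)(CO[Si](C)(C)C(C)(C)C)[C@H]12
F8 | step 13 | (1S,4aS,6R,8S,8aR)-6-{[tert-butyl(dimethyl)silyl]oxy}-8-({[tert-butyl(dimethyl)silyl]oxy}methyl)-4-ethenyl-3,4a,8-trimethyl-1,2,4a,5,6,7,8,8a-octahydronaphthalen-1-yl acetate | CC(=O)O[C@H]1CC(C)=C(C=C)[C@@]2(C)C[C@@H](O[Si](C)(C)C(C)(C)C)C[C@](C)(CO[Si](C)(C)C(C)(C)C)[C@H]12
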